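**Retrosynthetic overview**
1. The target is an (R)-4-phenylchroman-2-one. Its ring A has a free hydroxyl on C7 directly beside a ketone on C8, and C8 lies between C7–O and C8a–O1. An ortho-hydroxyaryl ketone of this kind is what an aryne gives when it inserts into the O–C(acyl) bond of a carboxylic acid.
2. Last disconnections: the two remaining O-methyl groups (BBr3) and the lactone bond O1–C2. The lactone ring is the only ring made in the route and is closed late, onto the C8a phenol, which is freed selectively because its methyl ether lies beside the C8 ketone.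
3. Key disconnection: C7–O and C8–C(=O) together, back to the C7≡C8 aryne (from an ortho-silylaryl triflate) and 3-(4-methoxyphenyl)propanoic acid.
4. The silyl triflate comes from a 4-hydroxy-2,6-dimethoxyphenyl ring by ortho-bromination, O-silylation, bromine–lithium exchange with retro-Brook shift and triflation.
5. The C4 stereocentre comes from rhodium/chiral diene conjugate phenylation of a tert-butyl (E)-cinnamate, made by Horner–Wadsworth–Emmons olefination of 4-(benzyloxy)-2,6-dimethoxybenzaldehyde. Ring A, the phenyl ring and the 4-hydroxyphenyl ring are bought.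

Key step: step 8

Remark on the chemistry: the single stereocentre is read from the SMILES as R. Positions are numbered as in the chroman-2-one (O1, C2, C3, C4, C4a, C5–C8, C8a; ring A is the benzo ring), also for the open-chain intermediates. The propanoate is carried as its tert-butyl ester so that it resists n-BuLi in step 7; BCl3 removes it in step 9.

**Step 1**
Reactants: 1 4-hydroxy-2,6-dimethoxybenzaldehyde
Product: 2 4-(benzyloxy)-2,6-dimethoxybenzaldehyde
Conditions: BnBr, K2CO3, DMF, rt
Reagents that add atoms: benzyl bromide, BrCc1ccccc1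
Why: Williamson etherification of the acidic para-formyl phenol; the benzyl ether keeps a phenoxide from deactivating the later Michael acceptor and is removable by hydrogenolysis.

**Step 2**
Reactants: 2 4-(benzyloxy)-2,6-dimethoxybenzaldehyde; 3 tert-butyl 2-(diethoxyphosphoryl)acetate
Product: 4 tert-butyl (E)-3-[4-(benzyloxy)-2,6-dimethoxyphenyl]prop-2-enoate
Conditions: NaH, THF, 0 °C → rt
Reagents that add atoms: none
Why: Horner–Wadsworth–Emmons olefination with a stabilised phosphonate anion should give the E-enoate, and 2,4,6-trialkoxybenzaldehydes are slow but competent partners.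

**Step 3**
Reactants: 4 tert-butyl (E)-3-[4-(benzyloxy)-2,6-dimethoxyphenyl]prop-2-enoate; 5 phenylboronic acid
Product: 6 tert-butyl (R)-3-[4-(benzyloxy)-2,6-dimethoxyphenyl]-3-phenylpropanoate
Conditions: [RhCl(C2H4)2]2 (2.5 mol %), (1S,4S)-2,5-diphenylbicyclo[2.2.2]octa-2,5-diene ((S,S)-Ph-bod*, 5.5 mol %), 5 (3 equiv), KOH (0.5 equiv), 1,4-dioxane/H2O 10:1, 50 °C
Reagents that add atoms: none
Why: Hayashi–Miyaura rhodium-catalysed asymmetric 1,4-addition, in which a phenylrhodium species inserts the E-enoate and water protonates the rhodium enolate; the S,S diene (antipode of the ligand that binds enones on the α-re face) should bind the α-si face, which places phenyl on the β-carbon so that C4 is R (ring A aryl > phenyl > CH2 > H).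

**Step 4**
Reactants: 6 tert-butyl (R)-3-[4-(benzyloxy)-2,6-dimethoxyphenyl]-3-phenylpropanoate
Product: 7 tert-butyl (R)-3-(4-hydroxy-2,6-dimethoxyphenyl)-3-phenylpropanoate
Conditions: H2 (1 atm), 10% Pd/C, EtOAc, rt
Reagents that add atoms: none
Why: Hydrogenolysis of the aryl benzyl ether; the tert-butyl ester, the methyl ethers and the all-carbon diarylmethine centre are inert to it.

**Step 5**
Reactants: 7 tert-butyl (R)-3-(4-hydroxy-2,6-dimethoxyphenyl)-3-phenylpropanoate
Product: 8 tert-butyl (R)-3-(3-bromo-4-hydroxy-2,6-dimethoxyphenyl)-3-phenylpropanoate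
Conditions: NBS (1.0 equiv), i-Pr2NH (10 mol %), CH2Cl2, −40 → 0 °C
Reagents that add atoms: N-bromosuccinimide, O=C1CCC(=O)N1Br
Why: Electrophilic aromatic bromination ortho to the free phenol; the para position is blocked and the two ortho carbons are equivalent by rotation about the aryl–C4 bond, so one equivalent in the cold should give a single monobromide.

**Step 6**
Reactants: 8 tert-butyl (R)-3-(3-bromo-4-hydroxy-2,6-dimethoxyphenyl)-3-phenylpropanoate
Product: 9 tert-butyl (R)-3-[3-bromo-2,6-dimethoxy-4-(trimethylsilyloxy)phenyl]-3-phenylpropanoate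
Conditions: (Me3Si)2NH, THF, 70 °C; concentrate, use crude
Reagents that add atoms: hexamethyldisilazane, C[Si](C)(C)N[Si](C)(C)C
Why: O-silylation of the phenol with a silazane, with ammonia as the only by-product, gives the aryl silyl ether needed for the O→C silyl shift.

**Step 7**
Reactants: 9 tert-butyl (R)-3-[3-bromo-2,6-dimethoxy-4-(trimethylsilyloxy)phenyl]-3-phenylpropanoate
Product: 12 tert-butyl (R)-3-[2,6-dimethoxy-4-(trifluoromethylsulfonyloxy)-3-(trimethylsilyl)phenyl]-3-phenylpropanoate, via aryllithium 10 (not isolated), via lithium phenoxide 11 (not isolated)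
Conditions: n-BuLi (1.1 equiv), THF, −100 °C; then Tf2O, −100 °C → rt
Reagents that add atoms: trifluoromethanesulfonic anhydride, O=S(=O)(OS(=O)(=O)C(F)(F)F)C(F)(F)F
Why: Bromine–lithium exchange at −100 °C is expected to outrun attack of n-BuLi on the hindered tert-butyl ester or its α-hydrogens, the ortho-lithiated silyl ether then undergoes the intramolecular 1,3 O→C silyl migration (retro-Brook rearrangement), and the lithium phenoxide is triflated in the same flask.

**Step 8**
Reactants: 12 tert-butyl (R)-3-[2,6-dimethoxy-4-(trifluoromethylsulfonyloxy)-3-(trimethylsilyl)phenyl]-3-phenylpropanoate; 13 3-(4-methoxyphenyl)propanoic acid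
Product: 16 tert-butyl (R)-3-{4-hydroxy-2,6-dimethoxy-3-[3-(4-methoxyphenyl)propanoyl]phenyl}-3-phenylpropanoate, via aryne 14 (not isolated), via aryl anion 15 (not isolated)
Conditions: 13 (1.2 equiv), CsF (4 equiv), THF, 125 °C, sealed tube
Reagents that add atoms: none
Why: Desilylation of 12 by fluoride with loss of triflate generates aryne 14 (C7≡C8); the carboxylate of 13 adds through oxygen to C7, and aryl anion 15 at C8 attacks its own ester carbonyl through a transient four-membered ring that opens to the C7 phenoxide and the C8 ketone, so C7–O and C8–C(=O) form together. The closest known reaction type is the fluoride-induced insertion of arynes into the C–O bond of carboxylic acids in hot THF, which gives ortho-hydroxyaryl ketones. No ring of the product is closed and no stereocentre is formed; the C4 centre has no hydrogen acidic enough for fluoride or carboxylate and should pass unchanged. The step needs regioselective addition across C7≡C8: the C8a methoxy group withdraws inductively, distorts the aryne so that C7 is the more electrophilic carbon, and crowds C8 (it is pushed toward C8 by the C4a side chain), whereas C7 has only the C6 hydrogen beside it, so oxygen should go to C7 and the anion should sit at C8 next to oxygen. It also needs acyl transfer within 15 to be faster than its protonation, which the high temperature, the weakly solvating THF, the slow aryne release from sparingly soluble CsF and the small excess of acid are chosen to favour. Because the two ring carbons ortho to the phenol in 7 are equivalent, only one silyl triflate and hence only one aryne can arise.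

**Step 9**
Reactants: 16 tert-butyl (R)-3-{4-hydroxy-2,6-dimethoxy-3-[3-(4-methoxyphenyl)propanoyl]phenyl}-3-phenylpropanoate
Product: 17 (R)-3-{2,4-dihydroxy-6-methoxy-3-[3-(4-methoxyphenyl)propanoyl]phenyl}-3-phenylpropanoic acid
Conditions: BCl3 (5 equiv), CH2Cl2, −78 → 0 °C; H2O
Reagents that add atoms: none
Why: Lewis-acid ether cleavage: the C8a methyl ether is ortho to the ketone and twisted out of plane between two ortho substituents, so BCl3 should cleave it (carbonyl-assisted demethylation) well before the C5 methyl ether and the anisole, while the tert-butyl ester is cleaved to the acid under the same conditions.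

**Step 10**
Reactants: 17 (R)-3-{2,4-dihydroxy-6-methoxy-3-[3-(4-methoxyphenyl)propanoyl]phenyl}-3-phenylpropanoic acid
Product: 18 (R)-7-hydroxy-5-methoxy-8-[3-(4-methoxyphenyl)propanoyl]-4-phenyl-3,4-dihydro-2H-chromen-2-one
Conditions: TsOH·H2O (10 mol %), toluene, 4 Å molecular sieves, 80 °C
Reagents that add atoms: none
Why: Acid-catalysed intramolecular esterification (lactonisation); the C8a phenol is the only hydroxyl ortho to the propanoic acid chain (C5 is still methylated, C7–OH is para), so only the wanted six-membered lactone can form, and C4 is not involved.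

**Step 11**
Reactants: 18 (R)-7-hydroxy-5-methoxy-8-[3-(4-methoxyphenyl)propanoyl]-4-phenyl-3,4-dihydro-2H-chromen-2-one
Product: 19 (R)-5,7-dihydroxy-8-[3-(4-hydroxyphenyl)propanoyl]-4-phenyl-3,4-dihydro-2H-chromen-2-one (CNP0246155.1)
Conditions: BBr3 (6 equiv), CH2Cl2, −78 → 0 °C; ice/H2O
Reagents that add atoms: none
Why: BBr3 demethylation of the two remaining aryl methyl ethers by bromide attack on the boron-complexed O-methyl groups; the aryl lactone is expected to survive anhydrous BBr3 at low temperature and a cold quench, which also avoids ring opening and re-closure onto the new C5 hydroxyl.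

**Compound list**
1 | 4-hydroxy-2,6-dimethoxybenzaldehyde | O=Cc1c(OC)cc(O)cc1OC | starting material
2 | 4-(benzyloxy)-2,6-dimethoxybenzaldehyde | O=Cc1c(OC)cc(OCc2ccccc2)cc1OC | intermediate
3 | tert-butyl 2-(diethoxyphosphoryl)acetate | CCOP(=O)(OCC)CC(=O)OC(C)(C)C | starting material
4 | tert-butyl (E)-3-[4-(benzyloxy)-2,6-dimethoxyphenyl]prop-2-enoate | CC(C)(C)OC(=O)/C=C/c1c(OC)cc(OCc2ccccc2)cc1OC | intermediate
5 | phenylboronic acid | OB(O)c1ccccc1 | starting material
6 | tert-butyl (R)-3-[4-(benzyloxy)-2,6-dimethoxyphenyl]-3-phenylpropanoate | CC(C)(C)OC(=O)C[C@H](c1ccccc1)c1c(OC)cc(OCc2ccccc2)cc1OC | intermediate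
7 | tert-butyl (R)-3-(4-hydroxy-2,6-dimethoxyphenyl)-3-phenylpropanoate | CC(C)(C)OC(=O)C[C@H](c1ccccc1)c1c(OC)cc(O)cc1OC | intermediate
8 | tert-butyl (R)-3-(3-bromo-4-hydroxy-2,6-dimethoxyphenyl)-3-phenylpropanoate | CC(C)(C)OC(=O)C[C@H](c1ccccc1)c1c(OC)cc(O)c(Br)c1OC | intermediate
9 | tert-butyl (R)-3-[3-bromo-2,6-dimethoxy-4-(trimethylsilyloxy)phenyl]-3-phenylpropanoate | CC(C)(C)OC(=O)C[C@H](c1ccccc1)c1c(OC)cc(O[Si](C)(C)C)c(Br)c1OC | intermediate
10 | tert-butyl (R)-3-[3-lithio-2,6-dimethoxy-4-(trimethylsilyloxy)phenyl]-3-phenylpropanoate (aryllithium, not isolated) | CC(C)(C)OC(=O)C[C@H](c1ccccc1)c1c(OC)cc(O[Si](C)(C)C)c([Li])c1OC | intermediate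
11 | lithium 4-[(R)-3-tert-butoxy-3-oxo-1-phenylpropyl]-3,5-dimethoxy-2-(trimethylsilyl)phenoxide (not isolated) | CC(C)(C)OC(=O)C[C@H](c1ccccc1)c1c(OC)cc(O[Li])c([Si](C)(C)C)c1OC | intermediate
12 | tert-butyl (R)-3-[2,6-dimethoxy-4-(trifluoromethylsulfonyloxy)-3-(trimethylsilyl)phenyl]-3-phenylpropanoate | CC(C)(C)OC(=O)C[C@H](c1ccccc1)c1c(OC)cc(OS(=O)(=O)C(F)(F)F)c([Si](C)(C)C)c1OC | intermediate
13 | 3-(4-methoxyphenyl)propanoic acid | COc1ccc(CCC(=O)O)cc1 | starting material
14 | tert-butyl (R)-3-(3,4-didehydro-2,6-dimethoxyphenyl)-3-phenylpropanoate (aryne, not isolated) | CC(C)(C)OC(=O)C[C@H](c1ccccc1)C1=C(OC)C#CC=C1OC | intermediate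
15 | tert-butyl (R)-3-{3-caesio-2,6-dimethoxy-4-[3-(4-methoxyphenyl)propanoyloxy]phenyl}-3-phenylpropanoate (aryl anion, not isolated) | CC(C)(C)OC(=O)C[C@H](c1ccccc1)c1c(OC)cc(OC(=O)CCc2ccc(OC)cc2)c([Cs])c1OC | intermediate
16 | tert-butyl (R)-3-{4-hydroxy-2,6-dimethoxy-3-[3-(4-methoxyphenyl)propanoyl]phenyl}-3-phenylpropanoate | CC(C)(C)OC(=O)C[C@H](c1ccccc1)c1c(OC)cc(O)c(C(=O)CCc2ccc(OC)cc2)c1OC | intermediate
17 | (R)-3-{2,4-dihydroxy-6-methoxy-3-[3-(4-methoxyphenyl)propanoyl]phenyl}-3-phenylpropanoic acid | OC(=O)C[C@H](c1ccccc1)c1c(OC)cc(O)c(C(=O)CCc2ccc(OC)cc2)c1O | intermediate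
18 | (R)-7-hydroxy-5-methoxy-8-[3-(4-methoxyphenyl)propanoyl]-4-phenyl-3,4-dihydro-2H-chromen-2-one | O=C1C[C@H](c2ccccc2)c2c(OC)cc(O)c(C(=O)CCc3ccc(OC)cc3)c2O1 | intermediate
19 | (R)-5,7-dihydroxy-8-[3-(4-hydroxyphenyl)propanoyl]-4-phenyl-3,4-dihydro-2H-chromen-2-one | O=C1C[C@H](c2ccccc2)c2c(O)cc(O)c(C(=O)CCc3ccc(O)cc3)c2O1 | target

**Totals**
Total step count: 11. Longest linear sequence: 11 steps (1 → 19).

**Steps most likely to fail**

Step 8. Aryl anion 15 may be protonated before it transfers the acyl group, so that only O-arylation occurs. The aryne may also be captured by the product phenoxide or by THF, or the carboxylate may add with the reverse regiochemistry. The fallback is a classical acylation that sets out from phenol 7 and comes back at 17. Acid 13 is converted with oxalyl chloride and catalytic DMF into 3-(4-methoxyphenyl)propanoyl chloride F1, which acylates 7 (Et3N, DMAP, CH2Cl2) to tert-butyl (R)-3-{2,6-dimethoxy-4-[3-(4-methoxyphenyl)propanoyloxy]phenyl}-3-phenylpropanoate F2. This is also the compound that protonation of 15 would give, so material diverted in step 8 can be fed in here. Fries rearrangement with TiCl4 in CH2Cl2 moves the acyl group to the carbon beside the oxygen (the two ortho positions are equivalent) and removes the tert-butyl group, giving (R)-3-{4-hydroxy-2,6-dimethoxy-3-[3-(4-methoxyphenyl)propanoyl]phenyl}-3-phenylpropanoic acid F3. Treatment of F3 with BCl3 as in step 9 gives 17.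

Step 3. Insertion of the electron-rich, doubly ortho-substituted enoate into the phenylrhodium bond may be so slow that protodeboronation consumes the boronic acid, or the facial discrimination may be insufficient. The fallback is an auxiliary-controlled cuprate addition that sets out from aldehyde 2 and comes back at 6. Knoevenagel–Doebner condensation of 2 with malonic acid (pyridine, piperidine, 90 °C) gives (E)-3-[4-(benzyloxy)-2,6-dimethoxyphenyl]prop-2-enoic acid F4. Pivaloyl chloride and Et3N convert it into the mixed pivalic anhydride F5, which is not isolated and acylates the lithium salt of (S)-4-phenyl-1,3-oxazolidin-2-one to give (S)-3-{(E)-3-[4-(benzyloxy)-2,6-dimethoxyphenyl]prop-2-enoyl}-4-phenyl-1,3-oxazolidin-2-one F6. PhMgBr with CuBr·SMe2 (THF, −40 → 0 °C) should add phenyl to the β-carbon of the magnesium-chelated s-cis enoyl imide from the face away from the auxiliary phenyl group, giving (S)-3-{(R)-3-[4-(benzyloxy)-2,6-dimethoxyphenyl]-3-phenylpropanoyl}-4-phenyl-1,3-oxazolidin-2-one F7. LiOH/H2O2 releases (R)-3-[4-(benzyloxy)-2,6-dimethoxyphenyl]-3-phenylpropanoic acid F8, and Boc2O with catalytic DMAP in t-BuOH esterifies it to 6.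

Step 7. n-BuLi or aryllithium 10 may attack the ester or remove its α-hydrogen before the silyl shift, or 10 may be quenched by proton transfer so that bromine is simply lost. The fallback avoids organolithium reagents; it sets out from 6 and comes back at 12. Iodination of 6 with N-iodosuccinimide (MeCN, catalytic TFA, 0 °C) at one of the two equivalent carbons ortho to the benzyloxy group gives tert-butyl (R)-3-[4-(benzyloxy)-3-iodo-2,6-dimethoxyphenyl]-3-phenylpropanoate F9. Iodine–magnesium exchange with i-PrMgCl·LiCl (THF, −20 °C), which tert-butyl esters tolerate, gives the arylmagnesium chloride F10, quenched in the flask with Me3SiCl to tert-butyl (R)-3-[4-(benzyloxy)-2,6-dimethoxy-3-(trimethylsilyl)phenyl]-3-phenylpropanoate F11. Hydrogenolysis (H2, Pd/C) gives tert-butyl (R)-3-[4-hydroxy-2,6-dimethoxy-3-(trimethylsilyl)phenyl]-3-phenylpropanoate F12, and Tf2O with pyridine (CH2Cl2, 0 °C) gives 12.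

**Further compounds**
F1 | step 8 | 3-(4-methoxyphenyl)propanoyl chloride | COc1ccc(CCC(=O)Cl)cc1
F2 | step 8 | tert-butyl (R)-3-{2,6-dimethoxy-4-[3-(4-methoxyphenyl)propanoyloxy]phenyl}-3-phenylpropanoate | CC(C)(C)OC(=O)C[C@H](c1ccccc1)c1c(OC)cc(OC(=O)CCc2ccc(OC)cc2)cc1OC
F3 | step 8 | (R)-3-{4-hydroxy-2,6-dimethoxy-3-[3-(4-methoxyphenyl)propanoyl]phenyl}-3-phenylpropanoic acid | OC(=O)C[C@H](c1ccccc1)c1c(OC)cc(O)c(C(=O)CCc2ccc(OC)cc2)c1OC
F4 | step 3 | (E)-3-[4-(benzyloxy)-2,6-dimethoxyphenyl]prop-2-enoic acid | OC(=O)/C=C/c1c(OC)cc(OCc2ccccc2)cc1OC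
F5 | step 3 | (E)-3-[4-(benzyloxy)-2,6-dimethoxyphenyl]prop-2-enoic pivalic anhydride (not isolated) | CC(C)(C)C(=O)OC(=O)/C=C/c1c(OC)cc(OCc2ccccc2)cc1OC
F6 | step 3 | (S)-3-{(E)-3-[4-(benzyloxy)-2,6-dimethoxyphenyl]prop-2-enoyl}-4-phenyl-1,3-oxazolidin-2-one | O=C1OC[C@H](c2ccccc2)N1C(=O)/C=C/c1c(OC)cc(OCc2ccccc2)cc1OC
F7 | step 3 | (S)-3-{(R)-3-[4-(benzyloxy)-2,6-dimethoxyphenyl]-3-phenylpropanoyl}-4-phenyl-1,3-oxazolidin-2-one | O=C1OC[C@H](c2ccccc2)N1C(=O)C[C@H](c1ccccc1)c1c(OC)cc(OCc2ccccc2)cc1OC
F8 | step 3 | (R)-3-[4-(benzyloxy)-2,6-dimethoxyphenyl]-3-phenylpropanoic acid | OC(=O)C[C@H](c1ccccc1)c1c(OC)cc(OCc2ccccc2)cc1OC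
F9 | step 7 | tert-butyl (R)-3-[4-(benzyloxy)-3-iodo-2,6-dimethoxyphenyl]-3-phenylpropanoate | CC(C)(C)OC(=O)C[C@H](c1ccccc1)c1c(OC)cc(OCc2ccccc2)c(I)c1OC
F10 | step 7 | arylmagnesium chloride from F9 (not isolated) | CC(C)(C)OC(=O)C[C@H](c1ccccc1)c1c(OC)cc(OCc2ccccc2)c([Mg]Cl)c1OC
F11 | step 7 | tert-butyl (R)-3-[4-(benzyloxy)-2,6-dimethoxy-3-(trimethylsilyl)phenyl]-3-phenylpropanoate | CC(C)(C)OC(=O)C[C@H](c1ccccc1)c1c(OC)cc(OCc2ccccc2)c([Si](C)(C)C)c1OC
F12 | step 7 | tert-butyl (R)-3-[4-hydroxy-2,6-dimethoxy-3-(trimethylsilyl)phenyl]-3-phenylpropanoate | CC(C)(C)OC(=O)C[C@H](c1ccccc1)c1c(OC)cc(O)c([Si](C)(C)C)c1OC
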